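The route rests on cutting the decalin at its ring-fusion bond C5–C10 (clerodane numbering), which makes the bicycle acyclic. The key step rebuilds both rings in one base-mediated cascade. Deacetylation unveils a C5 enolate that adds to C10 of an enal, closing ring B and creating the C5–C10 bond and the quaternary C5. Aldol condensation of the C3 methyl onto the C2 aldehyde then closes ring A as a C2=C3–C4=O enone. The step exploits the 1,5-relationship of C4 and C2 across C5–C10 and the C3=C4(C18) alkene, which is later drawn from the C4 ketone. The precursor is an open-chain diketo-enal whose C8 and C9 centres were set on a δ-lactone template.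

Key step: step 10

Remark: clerodane numbering is used throughout (ring A = C1–C5 and C10, ring B = C5–C10, C17/C18/C19/C20 = methyls on C8/C4/C5/C9, side chain C11–C16); the acyl group is read as icosanoyl, and the 4R sense of step 1 is assumed to follow from the choice of ligand enantiomer.

Step 1
Reactants: 1 5,6-dihydro-2H-pyran-2-one
Product: 2 (4R)-4-methyloxan-2-one
Conditions: MeMgBr, CuBr·SMe2 (cat.), JosiPhos-type ferrocenyl diphosphine (cat., enantiomer giving 4R), t-BuOMe, −78 °C; then 1 M HCl
Reagents that add atoms: methylmagnesium bromide, C[Mg]Br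
Why: Copper-catalysed asymmetric conjugate addition of a Grignard reagent to the cyclic enoate; the chiral diphosphine–copper complex selects the enoate face and so sets C8 (C4 of the lactone).

Step 2
Reactants: 2 (4R)-4-methyloxan-2-one
Product: 4 (3S,4R)-3,4-dimethyloxan-2-one, via lithium enolate 3 (not isolated)
Conditions: LiN(i-Pr)2, THF, −78 °C; MeI, −78 → −40 °C
Reagents that add atoms: iodomethane, CI
Why: Lactone enolate alkylation anti to the C4 methyl group should give mainly the trans isomer; this centre is planarised again in step 3, so both epimers are usable.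

Step 3
Reactants: 4 (3S,4R)-3,4-dimethyloxan-2-one; 5 acetaldehyde
Product: 7 (3R,4R)-3-(1-hydroxyethyl)-3,4-dimethyloxan-2-one (carbinol epimers), via lithium enolate 6 (not isolated)
Conditions: LiN(i-Pr)2, THF, −78 °C; 5, −78 °C; AcOH quench
Reagents that add atoms: none
Why: Aldol addition of the tetrasubstituted lactone enolate, whose C4 methyl is held pseudoaxial by allylic strain and shields one face, should occur anti to that methyl and so set the quaternary C9 with C20 cis to C17; the carbinol centre is removed in step 4.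

Step 4
Reactants: 7 (3R,4R)-3-(1-hydroxyethyl)-3,4-dimethyloxan-2-one
Product: 8 (3S,4R)-3-ethenyl-3,4-dimethyloxan-2-one
Conditions: Ph2S[OC(CF3)2Ph]2, CH2Cl2, 0 °C → rt
Reagents that add atoms: none
Why: Dehydration of the secondary alcohol through an alkoxysulfurane; the only β-hydrogens are those of the methyl group, so elimination can give only the terminal vinyl group, and the neutral conditions avoid retro-aldol cleavage.

Step 5
Reactants: 8 (3S,4R)-3-ethenyl-3,4-dimethyloxan-2-one
Product: 9 (2S,3R)-2-ethenyl-2,3-dimethylpentane-1,5-diol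
Conditions: LiAlH4, THF, 0 °C → rt; aqueous work-up
Reagents that add atoms: none
Why: Hydride reduction of the lactone to the diol; the vinyl group and both stereocentres are untouched.

Step 6
Reactants: 9 (2S,3R)-2-ethenyl-2,3-dimethylpentane-1,5-diol
Product: 10 (2S,3R)-2-ethenyl-5-iodo-2,3-dimethylpentan-1-ol
Conditions: I2, PPh3, imidazole (one equivalent each of I2 and PPh3), CH2Cl2, −20 → 0 °C
Reagents that add atoms: iodine, [I][I]
Why: Appel-type iodination by SN2 displacement of the alkoxyphosphonium ion should occur at the unhindered primary hydroxyl (C6), the neopentyl hydroxyl next to the quaternary carbon reacting much more slowly.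

Step 7
Reactants: 10 (2S,3R)-2-ethenyl-5-iodo-2,3-dimethylpentan-1-ol
Product: 11 (2S,3R)-2-ethenyl-5-iodo-2,3-dimethylpentanal
Conditions: Dess–Martin periodinane, NaHCO3, CH2Cl2, 0 °C → rt
Reagents that add atoms: none
Why: Dess–Martin oxidation of the neopentyl alcohol to the C10 aldehyde, which has no α-hydrogen and so cannot enolise or epimerise.

Step 8
Reactants: 11 (2S,3R)-2-ethenyl-5-iodo-2,3-dimethylpentanal; 12 3-methylpentane-2,4-dione
Product: 13 (2S,3R)-6-acetyl-2-ethenyl-2,3,6-trimethyl-7-oxooctanal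
Conditions: 12 (excess), K2CO3, DMF, 45 °C
Reagents that add atoms: none
Why: SN2 C-alkylation of the diketone enolate by the primary iodide installs the C3–C4–C5(C19) unit as a doubly acetylated, latent C5 enolate; the non-enolisable aldehyde survives the weak base.

Step 9
Reactants: 13 (2S,3R)-6-acetyl-2-ethenyl-2,3,6-trimethyl-7-oxooctanal; 14 (triphenylphosphoranylidene)acetaldehyde
Product: 15 (2E,4S,5R)-8-acetyl-4-ethenyl-4,5,8-trimethyl-9-oxodec-2-enal
Conditions: 14, toluene, 90 °C
Reagents that add atoms: none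
Why: Wittig olefination with the stabilised formyl ylide should give the E-enal (C10=C1–C2HO) at the aldehyde only, since the ketones do not react with a stabilised ylide.

Step 10
Reactants: 15 (2E,4S,5R)-8-acetyl-4-ethenyl-4,5,8-trimethyl-9-oxodec-2-enal
Product: 19 (4aR,5S,6R,8aR)-5-ethenyl-5,6,8a-trimethyl-4a,5,6,7,8,8a-hexahydronaphthalen-1(4H)-one, via keto-enal 16 (not isolated), via Michael adduct 17 (not isolated), via aldol 18 (not isolated)
Conditions: NaOMe (slight excess), MeOH, high dilution, 0 → 50 °C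
Reagents that add atoms: none
Why: Methoxide cleaves one acetyl group of the non-enolisable 1,3-diketone by retro-Claisen fragmentation, giving the C5 enolate of methyl ketone 16, which adds to C10, the β-carbon of the enal, to give keto-aldehyde 17; the C3 methyl enolate then attacks the C2 aldehyde and aldol 18 loses water to the conjugated enone. The closest known reaction type is the Robinson-type tandem Michael addition/aldol condensation of a 1,5-keto-aldehyde, here fully intramolecular and triggered by deacylation. Ring B closes by 6-(enolexo)-exo-trig Michael addition, which forms the C5–C10 bond, and ring A closes by 6-(enolendo)-exo-trig aldol addition followed by E1cB dehydration. C5 and C10 should be set in a chair-like transition state in which both trigonal carbons keep their exocyclic π-systems (enolate C4 and enal C1) pseudo-equatorial to avoid allylic 1,3-strain, which places C4 and C1 trans and leads to the trans-fused decalin with C19 axial. The face is chosen by the existing centres, chiefly C8: the chair with the C8 methyl and the C9 vinyl group equatorial and C20 axial is expected to be preferred, which puts C19 syn to C20 as required. The step needs Michael closure through C5 and not C3, and ring closure ahead of intermolecular condensation; the six-membered transition state (C3 would need an eight-membered one), the non-enolisable enal and high dilution should secure this.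

Step 11
Reactants: 19 (4aR,5S,6R,8aR)-5-ethenyl-5,6,8a-trimethyl-4a,5,6,7,8,8a-hexahydronaphthalen-1(4H)-one
Product: 21 (4aR,5S,6R,8aR)-5-ethenyl-5,6,8a-trimethyl-3,4,4a,5,6,7,8,8a-octahydronaphthalen-1-yl trifluoromethanesulfonate, via lithium enolate 20 (not isolated)
Conditions: LiBH(s-Bu)3, THF, −78 °C; then PhNTf2, −78 → 0 °C
Reagents that add atoms: N-phenylbis(trifluoromethanesulfonimide), O=S(=O)(N(c1ccccc1)S(=O)(=O)C(F)(F)F)C(F)(F)F
Why: Conjugate reduction of the cyclohexenone, which has no substituent at its β-carbon other than the ring and whose carbonyl is shielded by the quaternary C5, should give the C3=C4 enolate regiospecifically, which is O-triflated in the same flask.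

Step 12
Reactants: 21 (4aR,5S,6R,8aR)-5-ethenyl-5,6,8a-trimethyl-3,4,4a,5,6,7,8,8a-octahydronaphthalen-1-yl trifluoromethanesulfonate
Product: 22 (1S,2R,4aR,8aR)-1-ethenyl-1,2,4a,5-tetramethyl-1,2,3,4,4a,7,8,8a-octahydronaphthalene
Conditions: Me2CuLi (from CuI and MeLi), THF, −20 → 0 °C
Reagents that add atoms: lithium dimethylcuprate, [Li+].C[Cu-]C
Why: Coupling of the alkenyl triflate with the cuprate replaces OTf by the C18 methyl with the double bond fixed at C3=C4; the monosubstituted vinyl group is inert.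

Step 13
Reactants: 23 but-2-yne-1,4-diol
Product: 24 4-[(tert-butyldimethylsilyl)oxy]but-2-yn-1-ol
Conditions: TBSCl, imidazole, DMF, 0 °C → rt (diol in excess)
Reagents that add atoms: tert-butyldimethylsilyl chloride, CC(C)(C)[Si](C)(C)Cl
Why: Statistical monosilylation of the symmetrical diol, run with excess diol so that the monoether should dominate.

Step 14
Reactants: 24 4-[(tert-butyldimethylsilyl)oxy]but-2-yn-1-ol
Product: 26 (2Z)-4-[(tert-butyldimethylsilyl)oxy]-3-iodobut-2-en-1-ol, via alkenylalanate 25 (not isolated)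
Conditions: NaAlH2(OCH2CH2OMe)2, THF, 0 °C; then I2, −78 → 0 °C
Reagents that add atoms: iodine, [I][I]
Why: Hydroxyl-directed trans-hydroalumination places aluminium on the alkyne carbon distal to the free hydroxyl within a five-membered alkoxyaluminate, and iodinolysis with retention should give the Z-iodoalkene with iodine cis to CH2OH.

Step 15
Reactants: 22 (1S,2R,4aR,8aR)-1-ethenyl-1,2,4a,5-tetramethyl-1,2,3,4,4a,7,8,8a-octahydronaphthalene; 26 (2Z)-4-[(tert-butyldimethylsilyl)oxy]-3-iodobut-2-en-1-ol
Product: 28 (2E)-3-{[(tert-butyldimethylsilyl)oxy]methyl}-5-[(1S,2R,4aR,8aR)-1,2,4a,5-tetramethyl-1,2,3,4,4a,7,8,8a-octahydronaphthalen-1-yl]pent-2-en-1-ol, via B-alkyl-9-BBN 27 (not isolated)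
Conditions: 9-BBN, THF, rt; then 26, Pd(dppf)Cl2 (cat.), AsPh3, Cs2CO3, DMF/H2O, rt
Reagents that add atoms: none
Why: Anti-Markovnikov hydroboration of the monosubstituted vinyl group (the trisubstituted ring alkene does not react with 9-BBN) followed by B-alkyl Suzuki–Miyaura coupling through zerovalent palladium, which proceeds with retention at the iodoalkene and so places C12 cis to C15.

Step 16
Reactants: 28 (2E)-3-{[(tert-butyldimethylsilyl)oxy]methyl}-5-[(1S,2R,4aR,8aR)-1,2,4a,5-tetramethyl-1,2,3,4,4a,7,8,8a-octahydronaphthalen-1-yl]pent-2-en-1-ol; 29 icosanoyl chloride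
Product: 30 (2E)-3-{[(tert-butyldimethylsilyl)oxy]methyl}-5-[(1S,2R,4aR,8aR)-1,2,4a,5-tetramethyl-1,2,3,4,4a,7,8,8a-octahydronaphthalen-1-yl]pent-2-en-1-yl icosanoate
Conditions: 29, Et3N, DMAP (cat.), CH2Cl2, 0 °C → rt
Reagents that add atoms: none
Why: Acylation of the only free hydroxyl (C15–OH) by the acid chloride under nucleophilic catalysis.

Step 17
Reactants: 30 (2E)-3-{[(tert-butyldimethylsilyl)oxy]methyl}-5-[(1S,2R,4aR,8aR)-1,2,4a,5-tetramethyl-1,2,3,4,4a,7,8,8a-octahydronaphthalen-1-yl]pent-2-en-1-yl icosanoate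
Product: 31 (2E)-3-(hydroxymethyl)-5-[(1S,2R,4aR,8aR)-1,2,4a,5-tetramethyl-1,2,3,4,4a,7,8,8a-octahydronaphthalen-1-yl]pent-2-en-1-yl icosanoate (CNP0168335.1)
Conditions: HF·pyridine, pyridine, THF, 0 °C → rt
Reagents that add atoms: none
Why: Fluoride cleavage of the silyl ether under buffered conditions should leave the ester and both alkenes intact; acyl migration is excluded because C15 and C16 lie trans across the double bond.

Compound list
1 | 5,6-dihydro-2H-pyran-2-one | O=C1C=CCCO1 | starting material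
2 | (4R)-4-methyloxan-2-one | O=C1C[C@H](C)CCO1 | intermediate
3 | lithium enolate of 2 | [Li+].[O-]C1=C[C@H](C)CCO1 | intermediate
4 | (3S,4R)-3,4-dimethyloxan-2-one | C[C@H]1[C@H](C)CCOC1=O | intermediate
5 | acetaldehyde | CC=O | starting material
6 | lithium enolate of 4 | [Li+].[O-]C1=C(C)[C@H](C)CCO1 | intermediate
7 | (3R,4R)-3-(1-hydroxyethyl)-3,4-dimethyloxan-2-one | CC(O)[C@@]1(C)[C@H](C)CCOC1=O | intermediate
8 | (3S,4R)-3-ethenyl-3,4-dimethyloxan-2-one | C=C[C@@]1(C)[C@H](C)CCOC1=O | intermediate
9 | (2S,3R)-2-ethenyl-2,3-dimethylpentane-1,5-diol | C=C[C@@](CO)(C)[C@H](C)CCO | intermediate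
10 | (2S,3R)-2-ethenyl-5-iodo-2,3-dimethylpentan-1-ol | C=C[C@@](CO)(C)[C@H](C)CCI | intermediate
11 | (2S,3R)-2-ethenyl-5-iodo-2,3-dimethylpentanal | C=C[C@@](C=O)(C)[C@H](C)CCI | intermediate
12 | 3-methylpentane-2,4-dione | CC(=O)C(C)C(C)=O | starting material
13 | (2S,3R)-6-acetyl-2-ethenyl-2,3,6-trimethyl-7-oxooctanal | C=C[C@@](C=O)(C)[C@H](C)CCC(C)(C(C)=O)C(C)=O | intermediate
14 | (triphenylphosphoranylidene)acetaldehyde | O=CC=P(c1ccccc1)(c1ccccc1)c1ccccc1 | starting material
15 | (2E,4S,5R)-8-acetyl-4-ethenyl-4,5,8-trimethyl-9-oxodec-2-enal | C=C[C@@](/C=C/C=O)(C)[C@H](C)CCC(C)(C(C)=O)C(C)=O | intermediate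
16 | (2E,4S,5R)-4-ethenyl-4,5,8-trimethyl-9-oxodec-2-enal (C8 epimers) | C=C[C@@](/C=C/C=O)(C)[C@H](C)CCC(C)C(C)=O | intermediate
17 | 2-[(1R,2S,3R,6R)-6-acetyl-2-ethenyl-2,3,6-trimethylcyclohexyl]acetaldehyde | C=C[C@@]1(C)[C@H](C)CC[C@@](C)(C(C)=O)[C@@H]1CC=O | intermediate
18 | (4aR,5S,6R,8aR)-5-ethenyl-3-hydroxy-5,6,8a-trimethyloctahydronaphthalen-1(2H)-one | C=C[C@@]1(C)[C@H](C)CC[C@@]2(C)C(=O)CC(O)C[C@H]12 | intermediate
19 | (4aR,5S,6R,8aR)-5-ethenyl-5,6,8a-trimethyl-4a,5,6,7,8,8a-hexahydronaphthalen-1(4H)-one | C=C[C@@]1(C)[C@H](C)CC[C@@]2(C)C(=O)C=CC[C@H]12 | intermediate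
20 | lithium enolate from 1,4-reduction of 19 | [Li+].C=C[C@@]1(C)[C@H](C)CC[C@@]2(C)C([O-])=CCC[C@H]12 | intermediate
21 | (4aR,5S,6R,8aR)-5-ethenyl-5,6,8a-trimethyl-3,4,4a,5,6,7,8,8a-octahydronaphthalen-1-yl trifluoromethanesulfonate | C=C[C@@]1(C)[C@H](C)CC[C@@]2(C)C(OS(=O)(=O)C(F)(F)F)=CCC[C@H]12 | intermediate
22 | (1S,2R,4aR,8aR)-1-ethenyl-1,2,4a,5-tetramethyl-1,2,3,4,4a,7,8,8a-octahydronaphthalene | C=C[C@@]1(C)[C@H](C)CC[C@@]2(C)C(C)=CCC[C@H]12 | intermediate
23 | but-2-yne-1,4-diol | OCC#CCO | starting material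
24 | 4-[(tert-butyldimethylsilyl)oxy]but-2-yn-1-ol | OCC#CCO[Si](C)(C)C(C)(C)C | intermediate
25 | sodium cyclic alkenylalanate from 24 | [Na+].COCCO[Al-]1(OCCOC)OCC=C1CO[Si](C)(C)C(C)(C)C | intermediate
26 | (2Z)-4-[(tert-butyldimethylsilyl)oxy]-3-iodobut-2-en-1-ol | OC/C=C(\I)CO[Si](C)(C)C(C)(C)C | intermediate
27 | B-alkyl-9-BBN adduct of 22 | C1CCC2CCCC(C1)B2CC[C@@]1(C)[C@H](C)CC[C@@]2(C)C(C)=CCC[C@H]12 | intermediate
28 | (2E)-3-{[(tert-butyldimethylsilyl)oxy]methyl}-5-[(1S,2R,4aR,8aR)-1,2,4a,5-tetramethyl-1,2,3,4,4a,7,8,8a-octahydronaphthalen-1-yl]pent-2-en-1-ol | OC/C=C(/CO[Si](C)(C)C(C)(C)C)CC[C@@]1(C)[C@H](C)CC[C@@]2(C)C(C)=CCC[C@H]12 | intermediate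
29 | icosanoyl chloride | CCCCCCCCCCCCCCCCCCCC(Cl)=O | starting material
30 | (2E)-3-{[(tert-butyldimethylsilyl)oxy]methyl}-5-[(1S,2R,4aR,8aR)-1,2,4a,5-tetramethyl-1,2,3,4,4a,7,8,8a-octahydronaphthalen-1-yl]pent-2-en-1-yl icosanoate | CCCCCCCCCCCCCCCCCCCC(=O)OC/C=C(/CO[Si](C)(C)C(C)(C)C)CC[C@@]1(C)[C@H](C)CC[C@@]2(C)C(C)=CCC[C@H]12 | intermediate
31 | (2E)-3-(hydroxymethyl)-5-[(1S,2R,4aR,8aR)-1,2,4a,5-tetramethyl-1,2,3,4,4a,7,8,8a-octahydronaphthalen-1-yl]pent-2-en-1-yl icosanoate | CCCCCCCCCCCCCCCCCCCC(=O)OC/C=C(/CO)CC[C@@]1(C)[C@H](C)CC[C@@]2(C)C(C)=CCC[C@H]12 | target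

Total step count: 17. Longest linear sequence: 15 steps (steps 1–12, then 15–17).

Steps most likely to fail

Step 10. What may go wrong: loss of stereocontrol in the reversible Michael ring closure (closure through a cis-disposed or opposite-face chair, or equilibration by retro-Michael addition), and intermolecular aldol condensation of the enal outrunning the hindered ring closure. Fallback: the two ring closures are separated and ring B is closed by a Lewis-acid-promoted Mukaiyama–Michael addition under kinetic control. The fallback sets out from 13. Brief treatment with NaOMe in MeOH at 0 °C removes one acetyl group to give (2S,3R)-2-ethenyl-2,3,6-trimethyl-7-oxooctanal F1. TMSCl, NaI and Et3N in MeCN convert it into the more substituted silyl enol ether (2S,3R)-2-ethenyl-2,3,6-trimethyl-7-[(trimethylsilyl)oxy]oct-6-enal F2. Wittig reaction with 14 gives (2E,4S,5R)-4-ethenyl-4,5,8-trimethyl-9-[(trimethylsilyl)oxy]deca-2,8-dienal F3. TiCl4 in CH2Cl2 at −78 °C should then close ring B to give 17, now isolated, and KOH in MeOH effects the aldol condensation, so the fallback comes back to the route at 19.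

Step 8. What may go wrong: O-alkylation of the ambident diketone enolate and slow C-alkylation at a fully substituted carbon by an unactivated primary iodide. Fallback: the donor is introduced by an acetoacetic ester alkylation and unmasked by decarboxylation instead of deacetylation. The fallback sets out from 11. Alkylation of tert-butyl 2-methyl-3-oxobutanoate (NaH, DMF) should give tert-butyl (5R,6S)-2-acetyl-6-ethenyl-2,5,6-trimethyl-7-oxoheptanoate F4. Wittig reaction with 14 gives tert-butyl (5R,6S,7E)-2-acetyl-6-ethenyl-2,5,6-trimethyl-9-oxonon-7-enoate F5. CF3CO2H in CH2Cl2 followed by warming cleaves the tert-butyl ester and decarboxylates the β-keto acid, so the fallback comes back to the route at 16, which is then submitted to NaOMe in MeOH as in step 10.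

Step 9. What may go wrong: slow olefination at the neopentyl aldehyde and further olefination of the product enal by the formyl ylide (over-homologation). Fallback: the enal is built stepwise before the ketone unit is introduced. The fallback sets out from 11. Horner–Wadsworth–Emmons reaction with triethyl phosphonoacetate (LiCl, DBU, MeCN) should give ethyl (2E,4S,5R)-4-ethenyl-7-iodo-4,5-dimethylhept-2-enoate F6. Reduction with i-Bu2AlH (CH2Cl2, −78 °C) gives (2E,4S,5R)-4-ethenyl-7-iodo-4,5-dimethylhept-2-en-1-ol F7, and MnO2 oxidation gives (2E,4S,5R)-4-ethenyl-7-iodo-4,5-dimethylhept-2-enal F8. Alkylation of 12 with F8 (K2CO3, DMF) then comes back to the route at 15.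

Further compounds
F1 | step 10 | (2S,3R)-2-ethenyl-2,3,6-trimethyl-7-oxooctanal | C=C[C@@](C=O)(C)[C@H](C)CCC(C)C(C)=O
F2 | step 10 | (2S,3R)-2-ethenyl-2,3,6-trimethyl-7-[(trimethylsilyl)oxy]oct-6-enal | C=C[C@@](C=O)(C)[C@H](C)CCC(C)=C(C)O[Si](C)(C)C
F3 | step 10 | (2E,4S,5R)-4-ethenyl-4,5,8-trimethyl-9-[(trimethylsilyl)oxy]deca-2,8-dienal | C=C[C@@](/C=C/C=O)(C)[C@H](C)CCC(C)=C(C)O[Si](C)(C)C
F4 | step 8 | tert-butyl (5R,6S)-2-acetyl-6-ethenyl-2,5,6-trimethyl-7-oxoheptanoate | C=C[C@@](C=O)(C)[C@H](C)CCC(C)(C(C)=O)C(=O)OC(C)(C)C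
F5 | step 8 | tert-butyl (5R,6S,7E)-2-acetyl-6-ethenyl-2,5,6-trimethyl-9-oxonon-7-enoate | C=C[C@@](/C=C/C=O)(C)[C@H](C)CCC(C)(C(C)=O)C(=O)OC(C)(C)C
F6 | step 9 | ethyl (2E,4S,5R)-4-ethenyl-7-iodo-4,5-dimethylhept-2-enoate | C=C[C@@](/C=C/C(=O)OCC)(C)[C@H](C)CCI
F7 | step 9 | (2E,4S,5R)-4-ethenyl-7-iodo-4,5-dimethylhept-2-en-1-ol | C=C[C@@](/C=C/CO)(C)[C@H](C)CCI
F8 | step 9 | (2E,4S,5R)-4-ethenyl-7-iodo-4,5-dimethylhept-2-enal | C=C[C@@](/C=C/C=O)(C)[C@H](C)CCI
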